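**Retrosynthetic overview**
- The target comes from one acidic unmasking of a protected C6-alkylated isoflavone: three MOM ethers and one TBS ether fall, and a bis(silylmethyl)carbinol that hides the isopropenyl group collapses by Peterson elimination and protodesilylation.
- The C6–CH2 bond is made by a light-driven C–H alkylation of the 5-phenolate of an 8-prenyl isoflavone with a chiral primary iodide; the carbinol stereocentre is only carried along.
- The iodide comes in three steps from L-serine-derived methyl (R)-glycidate: iodide opening, silylation, double Me3SiCH2 addition to the ester.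
- The 8-prenyl isoflavone comes from orobol by MOM protection, 5-O-prenylation and para-Claisen–Cope rearrangement.
- Rings A and B are bought (phloroglucinol, 3,4-dihydroxyphenylacetic acid); ring C, the pyranone, is the only ring formed, in the first step.

Assumption: the target is the (R)-alcohol as drawn, and the numbered starting materials and all named reagents are commercial.

**Route**

Step 1
Reactants: 1 phloroglucinol; 2 3,4-dihydroxyphenylacetic acid
Product: 4 orobol [3-(3,4-dihydroxyphenyl)-5,7-dihydroxy-4H-chromen-4-one], via deoxybenzoin 3 (not isolated)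
Conditions: BF3·OEt2, 85 °C; then DMF, MsCl, 75 °C; aq. NaOAc work-up
Reagents that add atoms: N,N-dimethylformamide, CN(C)C=O
Why: Friedel–Crafts (Hoesch-type) C-acylation of the symmetric triol gives the deoxybenzoin, which is C-formylated by the DMF/MsCl Vilsmeier-type reagent and closes ring C (one-pot deoxybenzoin isoflavone synthesis); no stereocentre.

Step 2
Reactants: 4 orobol
Product: 5 3-[3,4-bis(methoxymethoxy)phenyl]-5-hydroxy-7-(methoxymethoxy)-4H-chromen-4-one
Conditions: MOMCl (3.3 equiv), i-Pr2NEt, CH2Cl2–DMF, 0 °C to rt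
Reagents that add atoms: chloromethyl methyl ether, COCCl
Why: Williamson-type MOM etherification of the three unchelated phenols; the 5-OH is hydrogen-bonded to the C4 carbonyl and stays free with an amine base.

Step 3
Reactants: 5 tri-MOM orobol
Product: 6 3-[3,4-bis(methoxymethoxy)phenyl]-7-(methoxymethoxy)-5-[(3-methylbut-2-en-1-yl)oxy]-4H-chromen-4-one
Conditions: prenol, PPh3, DIAD, THF, 0 °C to rt
Reagents that add atoms: 3-methylbut-2-en-1-ol, CC(C)=CCO
Why: Mitsunobu etherification of the only free phenol gives clean O-prenylation without C-alkylation or allylic transposition.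

Step 4
Reactants: 6 5-O-prenyl ether
Product: 9 3-[3,4-bis(methoxymethoxy)phenyl]-5-hydroxy-7-(methoxymethoxy)-8-(3-methylbut-2-en-1-yl)-4H-chromen-4-one, via ortho-dienone 7 (not isolated), via para-dienone 8 (not isolated)
Conditions: Eu(C10H10F7O2)3 [Eu(fod)3] (10 mol %), CHCl3, 60 °C
Reagents that add atoms: none
Why: Lewis-acid-catalysed para-Claisen–Cope rearrangement: a [3,3] shift to C6 gives the reverse-prenyl dienone, a Cope [3,3] shift moves the group to C8 as a normal prenyl, and enolisation frees the 5-OH again.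

Step 5
Reactants: 10 methyl (R)-glycidate
Product: 11 methyl (2S)-2-hydroxy-3-iodopropanoate
Conditions: LiI, AcOH, THF, 0 °C to rt
Reagents that add atoms: lithium iodide, [Li+].[I-]
Why: acid-assisted SN2 epoxide opening at the unsubstituted C3 (halohydrin formation); the C2–O bond is untouched, so the bought stereocentre is retained (the descriptor changes to S only through CIP priorities).

Step 6
Reactants: 11 iodohydrin ester
Product: 12 methyl (2S)-2-[(tert-butyldimethylsilyl)oxy]-3-iodopropanoate
Conditions: TBSOTf, 2,6-lutidine, CH2Cl2, −78 to 0 °C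
Reagents that add atoms: tert-butyldimethylsilyl trifluoromethanesulfonate, CC(C)(C)[Si](C)(C)OS(=O)(=O)C(F)(F)F
Why: silyl ether formation with a hindered, non-nucleophilic base blocks epoxide re-closure and avoids loss of HI; the stereocentre is not involved.

Step 7
Reactants: 12 silyloxy iodo ester
Product: 14 (3S)-3-[(tert-butyldimethylsilyl)oxy]-4-iodo-1-(trimethylsilyl)-2-[(trimethylsilyl)methyl]butan-2-ol, via silyl ketone 13 (not isolated)
Conditions: Me3SiCH2MgCl (4 equiv), anhydrous CeCl3 (4 equiv), THF, −78 to 0 °C; aq. NaHCO3 quench; Et3N-washed silica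
Reagents that add atoms: (trimethylsilyl)methylmagnesium chloride, C[Si](C)(C)C[Mg]Cl
Why: double addition of the weakly basic organocerium reagent to the ester (Bunnelle-type reaction) gives the bis(silylmethyl)carbinol, an acid-releasable, alkene-free and carbonyl-free stand-in for isopropenyl, without enolising the α-stereocentre or eliminating HI.

Step 8
Reactants: 9 8-prenyl 5-hydroxy isoflavone; 14 chiral iodide
Product: 15 3-[3,4-bis(methoxymethoxy)phenyl]-6-{(2R)-2-[(tert-butyldimethylsilyl)oxy]-3-hydroxy-4-(trimethylsilyl)-3-[(trimethylsilyl)methyl]butyl}-5-hydroxy-7-(methoxymethoxy)-8-(3-methylbut-2-en-1-yl)-4H-chromen-4-one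
Conditions: Cs2CO3 (2 equiv), degassed DMSO, 390 nm LEDs, 25 °C
Reagents that add atoms: none
Why: Proposed new method: photostimulated radical-chain ortho C–H alkylation of a chromone phenolate by an unactivated alkyl iodide; the excited caesium 5-phenolate of 9 reduces (or triplet-sensitises) the C–I bond of 14, the primary radical (no alkene, so no 1,2-vinyl shift; no carbonyl, so nothing the ortho phenolate can acylate) adds to C6, the only unsubstituted carbon ortho or para to O−, the resulting ketyl-type radical anion hands its electron to the next molecule of 14 (or the radical pairs with the phenoxyl radical), and proton loss re-aromatises; the stereocentre is β to the radical and untouched; closest known reaction types are photostimulated SRN1 C-alkylation of aryloxides and excited-phenolate electron-transfer alkylation of phenols.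

Step 9
Reactants: 15 protected C6-alkylated isoflavone
Product: 17 target CNP0305771.1 [3-(3,4-dihydroxyphenyl)-5,7-dihydroxy-6-[(2R)-2-hydroxy-3-methylbut-3-en-1-yl]-8-(3-methylbut-2-en-1-yl)-4H-chromen-4-one], via allylsilane 16 (not isolated)
Conditions: HCl (2 M) in MeOH–H2O (9:1), 45 °C
Reagents that add atoms: none
Why: acid triggers Peterson elimination of the tertiary β-hydroxysilane to the allylsilane and its protodesilylation to isopropenyl (regiospecific through the β-silyl cation), while the same medium cleaves the MOM acetals and the TBS ether; the carbinol C–O bond is never broken, so (R) is kept.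

**Compound list**

1 | phloroglucinol (benzene-1,3,5-triol) | Oc1cc(O)cc(O)c1 | starting material
2 | 3,4-dihydroxyphenylacetic acid | OC(=O)Cc1ccc(O)c(O)c1 | starting material
3 | 2-(3,4-dihydroxyphenyl)-1-(2,4,6-trihydroxyphenyl)ethan-1-one (deoxybenzoin, not isolated) | O=C(Cc1ccc(O)c(O)c1)c1c(O)cc(O)cc1O | intermediate
4 | orobol, 3-(3,4-dihydroxyphenyl)-5,7-dihydroxy-4H-chromen-4-one | O=c1c(-c2ccc(O)c(O)c2)coc2cc(O)cc(O)c12 | intermediate
5 | 3-[3,4-bis(methoxymethoxy)phenyl]-5-hydroxy-7-(methoxymethoxy)-4H-chromen-4-one | COCOc1cc(O)c2c(c1)occ(-c1ccc(OCOC)c(OCOC)c1)c2=O | intermediate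
6 | 3-[3,4-bis(methoxymethoxy)phenyl]-7-(methoxymethoxy)-5-[(3-methylbut-2-en-1-yl)oxy]-4H-chromen-4-one | COCOc1cc(OCC=C(C)C)c2c(c1)occ(-c1ccc(OCOC)c(OCOC)c1)c2=O | intermediate
7 | 3-[3,4-bis(methoxymethoxy)phenyl]-7-(methoxymethoxy)-6-(2-methylbut-3-en-2-yl)-4H-chromene-4,5(6H)-dione (ortho-dienone, C6 unassigned, not isolated) | COCOC1=CC2=C(C(=O)C1C(C)(C)C=C)C(=O)C(-c1ccc(OCOC)c(OCOC)c1)=CO2 | intermediate
8 | 3-[3,4-bis(methoxymethoxy)phenyl]-7-(methoxymethoxy)-8-(3-methylbut-2-en-1-yl)-4H-chromene-4,5(8H)-dione (para-dienone, C8 unassigned, not isolated) | COCOC1=CC(=O)C2=C(OC=C(-c3ccc(OCOC)c(OCOC)c3)C2=O)C1CC=C(C)C | intermediate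
9 | 3-[3,4-bis(methoxymethoxy)phenyl]-5-hydroxy-7-(methoxymethoxy)-8-(3-methylbut-2-en-1-yl)-4H-chromen-4-one | COCOc1cc(O)c2c(c1CC=C(C)C)occ(-c1ccc(OCOC)c(OCOC)c1)c2=O | intermediate
10 | methyl (2R)-oxirane-2-carboxylate, methyl (R)-glycidate | COC(=O)[C@H]1CO1 | starting material
11 | methyl (2S)-2-hydroxy-3-iodopropanoate | COC(=O)[C@H](O)CI | intermediate
12 | methyl (2S)-2-[(tert-butyldimethylsilyl)oxy]-3-iodopropanoate | COC(=O)[C@H](O[Si](C)(C)C(C)(C)C)CI | intermediate
13 | (3S)-3-[(tert-butyldimethylsilyl)oxy]-4-iodo-1-(trimethylsilyl)butan-2-one (not isolated) | C[Si](C)(C)CC(=O)[C@H](O[Si](C)(C)C(C)(C)C)CI | intermediate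
14 | (3S)-3-[(tert-butyldimethylsilyl)oxy]-4-iodo-1-(trimethylsilyl)-2-[(trimethylsilyl)methyl]butan-2-ol | C[Si](C)(C)CC(O)(C[Si](C)(C)C)[C@H](O[Si](C)(C)C(C)(C)C)CI | intermediate
15 | 3-[3,4-bis(methoxymethoxy)phenyl]-6-{(2R)-2-[(tert-butyldimethylsilyl)oxy]-3-hydroxy-4-(trimethylsilyl)-3-[(trimethylsilyl)methyl]butyl}-5-hydroxy-7-(methoxymethoxy)-8-(3-methylbut-2-en-1-yl)-4H-chromen-4-one | COCOc1c(C[C@@H](O[Si](C)(C)C(C)(C)C)C(O)(C[Si](C)(C)C)C[Si](C)(C)C)c(O)c2c(c1CC=C(C)C)occ(-c1ccc(OCOC)c(OCOC)c1)c2=O | intermediate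
16 | 3-[3,4-bis(methoxymethoxy)phenyl]-6-{(2R)-2-[(tert-butyldimethylsilyl)oxy]-3-[(trimethylsilyl)methyl]but-3-en-1-yl}-5-hydroxy-7-(methoxymethoxy)-8-(3-methylbut-2-en-1-yl)-4H-chromen-4-one (allylsilane, not isolated) | COCOc1c(C[C@@H](O[Si](C)(C)C(C)(C)C)C(=C)C[Si](C)(C)C)c(O)c2c(c1CC=C(C)C)occ(-c1ccc(OCOC)c(OCOC)c1)c2=O | intermediate
17 | 3-(3,4-dihydroxyphenyl)-5,7-dihydroxy-6-[(2R)-2-hydroxy-3-methylbut-3-en-1-yl]-8-(3-methylbut-2-en-1-yl)-4H-chromen-4-one | C=C(C)[C@H](O)Cc1c(O)c(CC=C(C)C)c2occ(-c3ccc(O)c(O)c3)c(=O)c2c1O | target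

**Step count and risks**

Total steps: 9. Longest linear sequence: 6 (steps 1, 2, 3, 4, 8, 9); the side-chain branch is steps 5–7.

Step 8 (the proposed new step) is the most likely to fail. Possible failures are O-alkylation of the phenolate, attack at the prenylated C8 or at C2 of ring C, or simple reduction of the iodide. The fallback uses known chemistry and sets out from 9. N-Iodosuccinimide (CH2Cl2, 0 °C) iodinates the only free ring-A position, ortho to the 5-OH, to give 3-[3,4-bis(methoxymethoxy)phenyl]-5-hydroxy-6-iodo-7-(methoxymethoxy)-8-(3-methylbut-2-en-1-yl)-4H-chromen-4-one F1. A nickel-catalysed cross-electrophile coupling of this aryl iodide with iodide 14 (NiI2, 4,4′-di-tert-butyl-2,2′-bipyridine, tetrakis(dimethylamino)ethene as soluble reductant, MeCN, 40 °C) then comes back to the route at 15.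

Step 9 is second. The acid may close the 7-OH or 5-OH onto the prenyl or isopropenyl group to give chromans, or ionise the allylic alcohol. The fallback sets out from 15 and separates the events under non-protic conditions. Silica gel in CH2Cl2 effects the Peterson elimination to allylsilane 16, now isolated. Bu4NF in wet THF at 40 °C then protodesilylates it and removes the TBS group to give 3-[3,4-bis(methoxymethoxy)phenyl]-5-hydroxy-6-[(2R)-2-hydroxy-3-methylbut-3-en-1-yl]-7-(methoxymethoxy)-8-(3-methylbut-2-en-1-yl)-4H-chromen-4-one F2. ZnBr2 with n-PrSH (CH2Cl2, 0 °C, minutes) cleaves the three MOM ethers and comes back at 17.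

Step 7 is third. The β-iodo ester or the silyl ketone 13 may lose HI under the organometallic reagent. The fallback sets out from 10 and adds the carbon before the iodide is present. Me3SiCH2MgCl/CeCl3 on the glycidate, whose epoxide is inert at −78 °C, gives 2-[(2R)-oxiran-2-yl]-1,3-bis(trimethylsilyl)propan-2-ol F3. LiI with one equivalent of AcOH (THF, 0 °C) opens the terminal epoxide carbon to (3S)-4-iodo-1-(trimethylsilyl)-2-[(trimethylsilyl)methyl]butane-2,3-diol F4. TBSCl/imidazole (DMF) silylates only the secondary hydroxyl and comes back at 14.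

**Further compounds**

F1 | step 8 | 3-[3,4-bis(methoxymethoxy)phenyl]-5-hydroxy-6-iodo-7-(methoxymethoxy)-8-(3-methylbut-2-en-1-yl)-4H-chromen-4-one | COCOc1c(I)c(O)c2c(c1CC=C(C)C)occ(-c1ccc(OCOC)c(OCOC)c1)c2=O
F2 | step 9 | 3-[3,4-bis(methoxymethoxy)phenyl]-5-hydroxy-6-[(2R)-2-hydroxy-3-methylbut-3-en-1-yl]-7-(methoxymethoxy)-8-(3-methylbut-2-en-1-yl)-4H-chromen-4-one | COCOc1c(C[C@@H](O)C(C)=C)c(O)c2c(c1CC=C(C)C)occ(-c1ccc(OCOC)c(OCOC)c1)c2=O
F3 | step 7 | 2-[(2R)-oxiran-2-yl]-1,3-bis(trimethylsilyl)propan-2-ol | C[Si](C)(C)CC(O)(C[Si](C)(C)C)[C@H]1CO1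
F4 | step 7 | (3S)-4-iodo-1-(trimethylsilyl)-2-[(trimethylsilyl)methyl]butane-2,3-diol | C[Si](C)(C)CC(O)(C[Si](C)(C)C)[C@H](O)CI
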